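## Structural features

The target is a p-terphenyl: a fully substituted central benzene ring (C1–C6, numbered from the carbon that carries the 3-hydroxybutanoate) joined through C3 and C6 to two 4-hydroxyphenyl rings. The four remaining ring carbons all bear oxygen. C1 and C4 are aryl esters of two different acids, (S)-3-hydroxybutanoic acid at C1 and 3-phenylpropanoic acid at C4, and C2 and C5 are free hydroxyls, so like groups always sit para to each other. The only stereocentre is the carbinol carbon of the hydroxybutanoyl chain (S); it is remote from the ring and best taken from the chiral pool. The fragile points are the two aryl esters, each next to a free phenol (acyl migration or cleavage under base), the C2/C5 hydroquinone (oxidation to the quinone) and the β-hydroxy ester (elimination to a crotonate). The real difficulty is not the carbon skeleton: apart from the identity of the two acyl groups the core is centrosymmetric, so four chemically similar ring oxygens must be told apart. The key step exploits the sequence O–C2, aryl–C3, O–C4, O–C5, aryl–C6, O–C1. C2 and C5 are para oxygen-bearing carbons, each flanked by one aryl-bearing and one oxygen-bearing carbon, which is what a carbene carbon (C2), a carbonyl ligand (C5), an enol ether (C1=C6) and an ynol ether (C3≡C4) assemble, each oxygen arriving with a different substituent.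

## Logic of the disconnections

24 ⇒ 23. The five O–benzyl bonds are cut (phenol oxygens at C2 and C5, the two outer phenols, the carbinol oxygen). All hydroxyls are released together in the last step, so no aryl ester ever meets a neighbouring free phenol under basic or strongly acidic conditions. The forward step must therefore be neutral and non-nucleophilic.

23 ⇒ 19 + 22. The acyl C–O bond of the C1 ester is cut. This separates the stereocentre from the core. The benzylated core is centrosymmetric apart from the two ester sites, so either para oxygen may receive either acid. The forward step must acylate a phenol flanked by a benzyloxy group and an aryl ring without eliminating the β-alkoxy group of the acid.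

22 ⇒ 21 ⇒ 20. The ethyl ester and the carbinol O–benzyl bond are cut. The stereocentre is bought with 20. No forward step may break its C–O bond or pass through a strongly basic alkoxide of the β-hydroxy ester.

19 ⇒ 18 ⇒ 16 (through 17). The O–CH2OMe bond at C1 is cut, then the acyl C–O bond at C4, whose oxygen is traced back to a silyl ether. The two para ester sites thus differ from each other (acetal against silyl ether) and from the two hydroxyl sites (benzyl ethers). Fluoride must touch only silicon, and the acetal must be cleaved without harming an aryl ester.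

16 ⇒ 15. The O–benzyl bond at C5 is cut, which exposes the one free phenol that the ring synthesis delivers. The forward alkylation must not let the neighbouring silyl group move from the C4 oxygen to the C5 oxygen, because that would exchange the roles of the two oxygens.

15 ⇒ 10 + 14. Three ring bonds are cut: C2–C3, C4–C5 and C5–C6. C5 and its oxygen go back to a carbonyl ligand. The hexasubstituted arene falls into an alkenylcarbene complex and an ynol ether, each carrying one aryl group and its oxygen substituents. The forward step must insert the alkyne in one orientation only and must close the six-membered ring with carbonyl insertion.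

10 ⇒ 8 ⇒ 4 + 5 (through 9, 7 and 6). The benzyl–oxygen bond of the carbene is cut, then the bond between the carbene carbon and the vinyl carbon. Direct O-benzylation of an acylchromate with a benzyl halide is unreliable, so the benzyloxy group is brought in by alcoholysis of an acyloxycarbene. The vinyl anion must be formed at the oxygen-bearing carbon of 4 in the presence of a benzyl ether.

4 ⇒ 2 ⇒ 1. The enol O–CH2OMe bond is cut, then the aldehyde is taken back to the alcohol. The acetal is chosen because it directs the later lithiation and is orthogonal to silyl and benzyl. The sensitive arylacetaldehyde 2 must be enolised completely before it can condense with itself.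

14 ⇒ 11 (through 12 and 13). The Si–O bond and the C–O bond of the ynol ether are cut. The oxygen is put on a terminal alkyne by oxidation of its acetylide, which needs no excess alkyllithium next to the benzyl ether, and a bulky silyl group ensures O-silylation of the ynolate.

## Other disconnections considered

Alternative 1: The ring is cut into three alkynes: the bond between the two tethered oxygen-bearing carbons, and the two bonds from the aryl-bearing carbons to an ynediether. Forward, the silylene-tethered bis(ynol ether) A1 and di-tert-butoxyethyne A2 would undergo a (2+2+2) cycloaddition on CpCo(CO)2 (monovalent cobalt) to give the benzodioxasilole A3.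
- In favour: it is the most convergent plan. It forms the hexasubstituted ring with all four oxygens and both aryl groups in one operation, the tether guarantees the para relation of the aryl groups, and the metal is catalytic where the chosen plan uses a full equivalent of chromium. On atom economy and on steps to the ring it is the better plan.
- Against, structure: the tether joins two adjacent oxygens and A2 supplies the other two adjacent oxygens, so A3 has a mirror plane that makes the oxygens equivalent in ortho pairs. The target needs the opposite pairing (like oxygens para). One oxygen of each pair would have to be acylated, with two different acids and in a para relation, with nothing in A3 to direct this.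
- Against, mechanism: A2 loses isobutene on mild heating, and electron-rich ynol ethers are prone to ketene formation and homo-oligomerisation on cobalt, so the risk is no smaller than that of the chosen benzannulation.
- Comparison: equal or better up to the arene; clearly worse on the problem that defines this target, the differentiation of four oxygens, which the chosen plan settles in the ring-forming step.

Alternative 2: Both aryl C–O(ester) bonds are cut, tracing the two acyloxy groups back to two aryl ketones. Forward, the hydroquinone diester A4 would undergo a twofold photo-Fries rearrangement, each acyl group moving from oxygen to the free ortho carbon. After benzylation of the two liberated phenols, the 1,4-diacylarene A5 would be oxidised with a peracid, and aryl migration in both Criegee intermediates would give the diester A6, the same substance as 23.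
- In favour: the para relation of the two esters and of the two hydroxyls follows from the two free positions of a 2,5-diarylhydroquinone, so no regiochemical question arises in the ring. The core comes from cheap symmetric materials by twofold cross-coupling, no stoichiometric transition metal is needed, and the endgame is the same single hydrogenolysis. On these points it equals or beats the chosen plan.
- Against, structure: the two acyl groups differ, so A4 requires desymmetrisation of a symmetric hydroquinone (statistical monoacylation or extra protecting-group steps). This is the same differentiation problem moved earlier.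
- Against, mechanism: the photo-Fries step runs through caged radical pairs and must place two acyl groups next to aryl rings, with decarbonylation and phenol formation as the usual losses. The double Baeyer–Villiger oxidation must act on two very hindered ketones of an electron-rich ring that a peracid can also hydroxylate, although the twist of such ketones and the migratory aptitude of the electron-rich aryl group favour the desired sense.
- Comparison: similar step count and identical endgame; less organometallic risk, but two steps of typically moderate efficiency in sequence and a desymmetrisation left to statistics, where the chosen plan differentiates all oxygens by construction.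

Alternative 3: The ring is cut at C1–C6 and C3–C4 (target numbering), between each aryl-bearing carbon and one neighbouring oxygen-bearing carbon, into two identical arylpyruvate units. Forward, two molecules of the ester A7 would condense head to tail under excess NaOMe, each benzylic carbon acylating the ester carbon of the other, to give the dihydroxyquinone A8. Reduction would give the tetrol A9, which must then be acylated twice.
- In favour: it follows the biosynthesis, reaches the complete carbon and oxygen skeleton in one step from a three-carbon building block, and needs no metal and no protecting group on the core. On step economy up to the core it is clearly the better plan.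
- Against, mechanism: the Claisen dimerisation competes with aldol dimerisation of the pyruvate, which leads to butenolides.
- Against, structure: A9 has four equivalent hydroxyls. The first acylation is unambiguous, but the second must pick the para oxygen over the ortho and meta ones with no directing element, and acyl groups migrate readily between neighbouring phenolic oxygens under basic acylation conditions.
- Comparison: the best route for symmetric tetraesters, but for this unsymmetrical para diester the short ring synthesis would be paid for with statistical acylations and separations of regioisomers. The chosen plan is longer to the ring but then runs through single compounds.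

Key step: step 6

Remarks on the chemistry:
- 4 is expected as a mixture of alkene isomers. The Z isomer is drawn, and 3 and 6–10 are drawn to match. Both isomers converge at 15 because the alkene carbon concerned becomes aromatic.
- 11 is taken as a purchasable starting material.
- The carbinol carbon has the same S arrangement in 20 and in 24, so no inversion is needed.

## Steps

Step 1
Reactants: 1 2-[4-(benzyloxy)phenyl]ethan-1-ol
Product: 2 [4-(benzyloxy)phenyl]acetaldehyde
Conditions: Dess–Martin periodinane, CH2Cl2, 0 °C → rt
Reagents that add atoms: none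
Why: Dess–Martin oxidation of a primary alcohol stops at the aldehyde under nearly neutral conditions, which suits an easily enolised arylacetaldehyde; the crude aldehyde should be used at once.

Step 2
Reactants: 2 [4-(benzyloxy)phenyl]acetaldehyde
Product: 4 1-(benzyloxy)-4-[(Z)-2-(methoxymethoxy)ethenyl]benzene, via potassium enolate 3 (not isolated)
Conditions: KN(SiMe3)2, THF, −78 °C (aldehyde added to the base); MOMCl, −78 → 0 °C
Reagents that add atoms: chloromethyl methyl ether, COCCl
Why: O-alkylation of a potassium enolate by a hard chloromethyl ether; the aryl-conjugated enolate should form completely at −78 °C under inverse addition, which keeps self-aldol reaction low, and the alkene geometry has no later consequence.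

Step 3
Reactants: 4 1-(benzyloxy)-4-[(Z)-2-(methoxymethoxy)ethenyl]benzene; 5 hexacarbonylchromium
Product: 8 tetramethylammonium pentacarbonyl{(2Z)-3-[4-(benzyloxy)phenyl]-2-(methoxymethoxy)prop-2-enoyl}chromate(1−), via α-lithio enol ether 6 (not isolated), via lithium acylchromate 7 (not isolated)
Conditions: s-BuLi (1.05 equiv), THF, −78 °C; Cr(CO)6, −78 → 0 °C; Me4NBr, H2O/CH2Cl2, rt
Reagents that add atoms: tetramethylammonium bromide, C[N+](C)(C)C.[Br-]
Why: Acetal-directed α-lithiation of an enol ether followed by addition of the vinyllithium to a carbonyl ligand (Fischer acylmetalate synthesis); chelation by the acetal oxygens should make the vinylic C–H the kinetic site at −78 °C with one equivalent of base, ahead of the benzylic OCH2 protons. Cation exchange gives a salt that can be dried before acylation.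

Step 4
Reactants: 8 tetramethylammonium pentacarbonyl{(2Z)-3-[4-(benzyloxy)phenyl]-2-(methoxymethoxy)prop-2-enoyl}chromate(1−)
Product: 10 pentacarbonyl{(benzyloxy)[(Z)-2-[4-(benzyloxy)phenyl]-1-(methoxymethoxy)ethenyl]methylidene}chromium, via acetoxycarbene complex 9 (not isolated)
Conditions: AcBr, CH2Cl2, −40 °C; BnOH, −40 °C → rt
Reagents that add atoms: benzyl alcohol, OCc1ccccc1
Why: O-acylation of the acylmetalate gives a highly electrophilic acyloxycarbene in which benzyl alcohol displaces acetate by addition–elimination at the carbene carbon; this is the standard route to alkoxycarbene complexes whose alkyl group cannot come from an oxonium salt.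

Step 5
Reactants: 11 1-(benzyloxy)-4-ethynylbenzene
Product: 14 {[4-(benzyloxy)phenyl]ethynyloxy}tri(propan-2-yl)silane, via lithium acetylide 12 (not isolated), via lithium ynolate 13 (not isolated)
Conditions: n-BuLi, THF, −78 °C; t-BuOOLi (from t-BuOOH and LiN(SiMe3)2, THF, −78 °C), −78 → 0 °C; TIPSOTf, −78 °C → rt
Reagents that add atoms: tert-butyl hydroperoxide, CC(C)(C)OO; tri(propan-2-yl)silyl trifluoromethanesulfonate, CC(C)[Si](OS(=O)(=O)C(F)(F)F)(C(C)C)C(C)C
Why: Electrophilic oxygen transfer from the lithium peroxide to the acetylide gives the ynolate, which a bulky silyl triflate captures on oxygen (a small silyl group would go to carbon). No alkyllithium is present above −78 °C, so the benzyl ether is safe.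

Step 6
Reactants: 10 pentacarbonyl{(benzyloxy)[(Z)-2-[4-(benzyloxy)phenyl]-1-(methoxymethoxy)ethenyl]methylidene}chromium; 14 {[4-(benzyloxy)phenyl]ethynyloxy}tri(propan-2-yl)silane
Product: 15 4-(benzyloxy)-3,6-bis[4-(benzyloxy)phenyl]-5-(methoxymethoxy)-2-{[tri(propan-2-yl)silyl]oxy}phenol
Conditions: THF (0.1 M), 50 °C, Ar; then air, MeCN, rt
Reagents that add atoms: none
Why: Proposed new method: Heating should release one cis carbonyl ligand from 10 and let 14 take its place; insertion into the chromium–carbene bond is expected to join the nucleophilic aryl-bearing alkyne carbon to the electrophilic carbene carbon (C2–C3) and to leave the siloxy carbon as the new oxygen-stabilised carbene carbon, the sense known for ynamine and alkoxyalkyne insertions into Fischer carbenes. Migration of a carbonyl ligand onto that carbon (C4–C5) gives a chromium-bound dienylketene, whose thermal 6π electrocyclisation (C5–C6) closes the one new ring, the central benzene, as a cyclohexadienone that tautomerises to the phenol; air then frees the arene from the Cr(CO)3 fragment. The closest known reaction type is the Dötz benzannulation of α-alkoxyalkenyl(alkoxy)carbene complexes of zerovalent chromium with internal alkynes and with heteroatom-substituted alkynes such as alkynylboronates; a siloxyalkyne has not been shown as the alkyne partner. No stereocentre is formed. The selectivity needed is the regiochemistry of insertion, and here the electronic polarisation of the ynol ether and the usual steric rule (the larger alkyne end, OTIPS, next to the carbonyl-derived carbon) point the same way. The second requirement, carbonyl insertion instead of five-membered ring closure, is favoured by the alkenyl carbene, the alkoxy donor and the moderate temperature in THF. The four ring oxygens emerge as OH, OTIPS, OBn and OMOM, so each later operation addresses one oxygen only.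

Step 7
Reactants: 15 4-(benzyloxy)-3,6-bis[4-(benzyloxy)phenyl]-5-(methoxymethoxy)-2-{[tri(propan-2-yl)silyl]oxy}phenol
Product: 16 {2,5-bis(benzyloxy)-3,6-bis[4-(benzyloxy)phenyl]-4-(methoxymethoxy)phenoxy}tri(propan-2-yl)silane
Conditions: BnOH, PPh3, DIAD, toluene, 0 °C → rt
Reagents that add atoms: benzyl alcohol, OCc1ccccc1
Why: Mitsunobu etherification of a phenol with a primary benzylic alcohol. No free metal phenoxide is formed, which is meant to prevent transfer of the neighbouring silyl group to the new phenol oxygen, the one event that would exchange the roles of the two oxygens.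

Step 8
Reactants: 16 {2,5-bis(benzyloxy)-3,6-bis[4-(benzyloxy)phenyl]-4-(methoxymethoxy)phenoxy}tri(propan-2-yl)silane
Product: 18 2,5-bis(benzyloxy)-3,6-bis[4-(benzyloxy)phenyl]-4-(methoxymethoxy)phenyl 3-phenylpropanoate, via tetrabutylammonium phenoxide 17 (not isolated)
Conditions: TBAF, THF, 0 °C; then PhCH2CH2COCl, Et3N, DMAP (cat.), 0 °C → rt
Reagents that add atoms: 3-phenylpropanoyl chloride, O=C(Cl)CCc1ccccc1
Why: Fluoride cleaves the aryl silyl ether; the resulting ammonium phenoxide has only ether and aryl neighbours, so nothing can migrate, and it is acylated in the same flask by the acid chloride, which avoids isolating an oxidation-prone phenol.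

Step 9
Reactants: 18 2,5-bis(benzyloxy)-3,6-bis[4-(benzyloxy)phenyl]-4-(methoxymethoxy)phenyl 3-phenylpropanoate
Product: 19 2,5-bis(benzyloxy)-3,6-bis[4-(benzyloxy)phenyl]-4-hydroxyphenyl 3-phenylpropanoate
Conditions: ZnBr2, n-PrSH, CH2Cl2, 0 °C
Reagents that add atoms: none
Why: Lewis acid activation of the acetal with capture of the methoxymethyl cation by the thiol removes an aryl MOM ether quickly without protic acid or alcohol solvent, so the aryl ester and the benzyl ethers should be untouched and the cation cannot alkylate the electron-rich rings.

Step 10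
Reactants: 20 ethyl (3S)-3-hydroxybutanoate
Product: 21 ethyl (3S)-3-(benzyloxy)butanoate
Conditions: benzyl 2,2,2-trichloroacetimidate, TfOH (cat.), CH2Cl2/cyclohexane, 0 °C → rt
Reagents that add atoms: benzyl 2,2,2-trichloroacetimidate, N=C(OCc1ccccc1)C(Cl)(Cl)Cl
Why: Acid-catalysed O-benzylation with the trichloroacetimidate avoids the alkoxide that would trigger retro-aldol cleavage or elimination of a β-hydroxy ester. The C–O bond of the stereocentre is not broken, so the S configuration of the chiral-pool ester is kept.

Step 11
Reactants: 21 ethyl (3S)-3-(benzyloxy)butanoate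
Product: 22 (3S)-3-(benzyloxy)butanoic acid
Conditions: LiOH, THF/H2O, 0 °C → rt; then 1 M HCl
Reagents that add atoms: lithium hydroxide, [Li+].[OH-]
Why: Mild saponification of the ethyl ester; hydroxide at 0 °C should not eliminate the β-benzyloxy group at a useful rate, and the stereocentre is not α to the carbonyl.

Step 12
Reactants: 19 2,5-bis(benzyloxy)-3,6-bis[4-(benzyloxy)phenyl]-4-hydroxyphenyl 3-phenylpropanoate; 22 (3S)-3-(benzyloxy)butanoic acid
Product: 23 2,5-bis(benzyloxy)-3,6-bis[4-(benzyloxy)phenyl]-4-[(3-phenylpropanoyl)oxy]phenyl (3S)-3-(benzyloxy)butanoate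
Conditions: EDC·HCl, DMAP, CH2Cl2, 0 °C → rt
Reagents that add atoms: none
Why: Steglich esterification; the acylpyridinium ion formed with DMAP is reactive enough for a phenol flanked by a benzyloxy group and an aryl ring, and the medium is too weakly basic to eliminate the β-benzyloxy group. The free phenol has no acyl neighbour, so the existing ester cannot migrate.

Step 13
Reactants: 23 2,5-bis(benzyloxy)-3,6-bis[4-(benzyloxy)phenyl]-4-[(3-phenylpropanoyl)oxy]phenyl (3S)-3-(benzyloxy)butanoate
Product: 24 2,5-dihydroxy-3,6-bis(4-hydroxyphenyl)-4-[(3-phenylpropanoyl)oxy]phenyl (3S)-3-hydroxybutanoate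
Conditions: H2 (1 atm), 10% Pd/C, EtOAc (degassed), rt
Reagents that add atoms: none
Why: Hydrogenolysis removes the four aryl benzyl ethers and the alkyl benzyl ether in one neutral operation, the only kind of final step that leaves aryl esters next to free phenols in place. A non-nucleophilic solvent excludes transesterification, and exclusion of air protects the hydroquinone.

## Compound list

1 | 2-[4-(benzyloxy)phenyl]ethan-1-ol | OCCc1ccc(OCc2ccccc2)cc1 | starting material
2 | [4-(benzyloxy)phenyl]acetaldehyde | O=CCc1ccc(OCc2ccccc2)cc1 | intermediate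
3 | potassium (Z)-2-[4-(benzyloxy)phenyl]ethen-1-olate | [K+].[O-]/C=C\c1ccc(OCc2ccccc2)cc1 | intermediate
4 | 1-(benzyloxy)-4-[(Z)-2-(methoxymethoxy)ethenyl]benzene | COCO/C=C\c1ccc(OCc2ccccc2)cc1 | intermediate
5 | hexacarbonylchromium | O=C=[Cr](=C=O)(=C=O)(=C=O)(=C=O)=C=O | starting material
6 | {(Z)-2-[4-(benzyloxy)phenyl]-1-(methoxymethoxy)ethenyl}lithium | [Li]/C(OCOC)=C/c1ccc(OCc2ccccc2)cc1 | intermediate
7 | lithium pentacarbonyl{(2Z)-3-[4-(benzyloxy)phenyl]-2-(methoxymethoxy)prop-2-enoyl}chromate(1−) | [Li+].[O-]C(/C(OCOC)=C/c1ccc(OCc2ccccc2)cc1)=[Cr](=C=O)(=C=O)(=C=O)(=C=O)=C=O | intermediate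
8 | tetramethylammonium pentacarbonyl{(2Z)-3-[4-(benzyloxy)phenyl]-2-(methoxymethoxy)prop-2-enoyl}chromate(1−) | C[N+](C)(C)C.[O-]C(/C(OCOC)=C/c1ccc(OCc2ccccc2)cc1)=[Cr](=C=O)(=C=O)(=C=O)(=C=O)=C=O | intermediate
9 | pentacarbonyl{(acetyloxy)[(Z)-2-[4-(benzyloxy)phenyl]-1-(methoxymethoxy)ethenyl]methylidene}chromium | CC(=O)OC(/C(OCOC)=C/c1ccc(OCc2ccccc2)cc1)=[Cr](=C=O)(=C=O)(=C=O)(=C=O)=C=O | intermediate
10 | pentacarbonyl{(benzyloxy)[(Z)-2-[4-(benzyloxy)phenyl]-1-(methoxymethoxy)ethenyl]methylidene}chromium | O=C=[Cr](=C=O)(=C=O)(=C=O)(=C=O)=C(OCc1ccccc1)/C(OCOC)=C/c1ccc(OCc2ccccc2)cc1 | intermediate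
11 | 1-(benzyloxy)-4-ethynylbenzene | C#Cc1ccc(OCc2ccccc2)cc1 | starting material
12 | {[4-(benzyloxy)phenyl]ethynyl}lithium | [Li]C#Cc1ccc(OCc2ccccc2)cc1 | intermediate
13 | lithium 2-[4-(benzyloxy)phenyl]ethyn-1-olate | [Li+].[O-]C#Cc1ccc(OCc2ccccc2)cc1 | intermediate
14 | {[4-(benzyloxy)phenyl]ethynyloxy}tri(propan-2-yl)silane | CC(C)[Si](OC#Cc1ccc(OCc2ccccc2)cc1)(C(C)C)C(C)C | intermediate
15 | 4-(benzyloxy)-3,6-bis[4-(benzyloxy)phenyl]-5-(methoxymethoxy)-2-{[tri(propan-2-yl)silyl]oxy}phenol | Oc1c(O[Si](C(C)C)(C(C)C)C(C)C)c(-c2ccc(OCc3ccccc3)cc2)c(OCc2ccccc2)c(OCOC)c1-c1ccc(OCc2ccccc2)cc1 | intermediate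
16 | {2,5-bis(benzyloxy)-3,6-bis[4-(benzyloxy)phenyl]-4-(methoxymethoxy)phenoxy}tri(propan-2-yl)silane | CC(C)[Si](Oc1c(OCc2ccccc2)c(-c2ccc(OCc3ccccc3)cc2)c(OCOC)c(OCc2ccccc2)c1-c1ccc(OCc2ccccc2)cc1)(C(C)C)C(C)C | intermediate
17 | tetrabutylammonium 2,5-bis(benzyloxy)-3,6-bis[4-(benzyloxy)phenyl]-4-(methoxymethoxy)phenolate | CCCC[N+](CCCC)(CCCC)CCCC.[O-]c1c(OCc2ccccc2)c(-c2ccc(OCc3ccccc3)cc2)c(OCOC)c(OCc2ccccc2)c1-c1ccc(OCc2ccccc2)cc1 | intermediate
18 | 2,5-bis(benzyloxy)-3,6-bis[4-(benzyloxy)phenyl]-4-(methoxymethoxy)phenyl 3-phenylpropanoate | O=C(CCc1ccccc1)Oc1c(OCc2ccccc2)c(-c2ccc(OCc3ccccc3)cc2)c(OCOC)c(OCc2ccccc2)c1-c1ccc(OCc2ccccc2)cc1 | intermediate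
19 | 2,5-bis(benzyloxy)-3,6-bis[4-(benzyloxy)phenyl]-4-hydroxyphenyl 3-phenylpropanoate | O=C(CCc1ccccc1)Oc1c(OCc2ccccc2)c(-c2ccc(OCc3ccccc3)cc2)c(O)c(OCc2ccccc2)c1-c1ccc(OCc2ccccc2)cc1 | intermediate
20 | ethyl (3S)-3-hydroxybutanoate | C[C@H](O)CC(=O)OCC | starting material
21 | ethyl (3S)-3-(benzyloxy)butanoate | C[C@H](OCc1ccccc1)CC(=O)OCC | intermediate
22 | (3S)-3-(benzyloxy)butanoic acid | C[C@H](OCc1ccccc1)CC(=O)O | intermediate
23 | 2,5-bis(benzyloxy)-3,6-bis[4-(benzyloxy)phenyl]-4-[(3-phenylpropanoyl)oxy]phenyl (3S)-3-(benzyloxy)butanoate | C[C@H](OCc1ccccc1)CC(=O)Oc1c(OCc2ccccc2)c(-c2ccc(OCc3ccccc3)cc2)c(OC(=O)CCc2ccccc2)c(OCc2ccccc2)c1-c1ccc(OCc2ccccc2)cc1 | intermediate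
24 | 2,5-dihydroxy-3,6-bis(4-hydroxyphenyl)-4-[(3-phenylpropanoyl)oxy]phenyl (3S)-3-hydroxybutanoate | C[C@H](O)CC(=O)Oc1c(O)c(-c2ccc(O)cc2)c(OC(=O)CCc2ccccc2)c(O)c1-c1ccc(O)cc1 | target

## Step count and least certain steps

Total: 13 steps. Longest linear sequence: 10 steps (steps 1, 2, 3, 4, 6, 7, 8, 9, 12, 13).

Step 6 (key step, proposed new method).
- What may go wrong: the alkyne inserts in the opposite orientation; the sequence stalls at the siloxy-stabilised carbene formed after insertion; the ring closes without carbonyl insertion to a five-membered ring; or the ketene intermediate is intercepted by a second ynol ether. The donor on the new carbene carbon lowers its electrophilicity and therefore the rate of carbonyl insertion.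
- Fallback (known chemistry): use an alkynylboronate as the alkyne partner and turn the C–B bond into the C–O bond afterwards. It sets out from 10 and 11 and returns at 18.
- Course: 11 is deprotonated with n-BuLi (giving 12), borylated with 2-isopropoxy-4,4,5,5-tetramethyl-1,3,2-dioxaborolane and treated with HCl in Et2O to give 2-{[4-(benzyloxy)phenyl]ethynyl}-4,4,5,5-tetramethyl-1,3,2-dioxaborolane F1. Benzannulation of 10 with F1 under the conditions of step 6, a known variant that places the boryl group next to the new hydroxyl, should give 4-(benzyloxy)-3,6-bis[4-(benzyloxy)phenyl]-5-(methoxymethoxy)-2-(4,4,5,5-tetramethyl-1,3,2-dioxaborolan-2-yl)phenol F2. Williamson benzylation (BnBr, K2CO3, DMF), now with no silyl group that could migrate, should give 2-{2,5-bis(benzyloxy)-3,6-bis[4-(benzyloxy)phenyl]-4-(methoxymethoxy)phenyl}-4,4,5,5-tetramethyl-1,3,2-dioxaborolane F3. Oxidation of the C–B bond (NaBO3·4H2O, THF/H2O) should give 2,5-bis(benzyloxy)-3,6-bis[4-(benzyloxy)phenyl]-4-(methoxymethoxy)phenol F4, which is acylated with 3-phenylpropanoyl chloride (Et3N, DMAP) to reach 18.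

Step 3.
- What may go wrong: competing deprotonation at the benzylic OCH2 group of the aryl benzyl ether, because its kinetic acidity toward s-BuLi is not far from that of the vinylic C–H; and loss of lithium alkoxide from the α-lithio enol ether if it warms before it meets Cr(CO)6.
- Fallback: make the acylchromate without any organolithium, by acylating the pentacarbonylchromate dianion. It sets out from 5 and returns at 8.
- Course: aldol condensation of methyl (methoxymethoxy)acetate with 4-(benzyloxy)benzaldehyde (LiN(iPr)2, THF, −78 °C; then MsCl, Et3N; then DBU) should give methyl (2Z)-3-[4-(benzyloxy)phenyl]-2-(methoxymethoxy)prop-2-enoate F5. Hydrolysis with LiOH gives (2Z)-3-[4-(benzyloxy)phenyl]-2-(methoxymethoxy)prop-2-enoic acid F6. Neutral chlorination with 1-chloro-N,N,2-trimethylprop-1-en-1-amine gives (2Z)-3-[4-(benzyloxy)phenyl]-2-(methoxymethoxy)prop-2-enoyl chloride F7. Reduction of 5 with two equivalents of KC8 in THF gives dipotassium pentacarbonylchromate(2−) F8, which is acylated by F7 at −78 °C; cation exchange with Me4NBr then gives 8.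

Step 7.
- What may go wrong: slow etherification, because the phenol is flanked by the OTIPS group and an aryl ring, so the azodicarboxylate adduct is alkylated instead; or silyl transfer from the neighbouring oxygen within the phenoxide ion pair, which would give the regioisomeric benzyl ether.
- Fallback: change from redox condensation to direct SN2 alkylation of a phenoxide that is consumed as it forms. 15 is added slowly to Cs2CO3, Bu4NI and a large excess of BnBr in DMF at 0 °C. It sets out from 15 and returns at 16, with no new compound.
- If silyl transfer is faster than alkylation under all conditions, the boronate sequence through F1–F4 removes the silyl ether from the problem altogether.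

Step 2.
- What may go wrong: self-aldol condensation of the arylacetaldehyde before the enolate is complete, or C-alkylation, because aldehyde and enolate coexist for a moment.
- Fallback: generate the enolate in the absence of free aldehyde. It sets out from 2 and returns at 4.
- Course: 2 is silylated (TMSCl, Et3N, DMF, 80 °C) to {[(Z)-2-[4-(benzyloxy)phenyl]ethenyl]oxy}trimethylsilane F9. The silyl enol ether is cleaved with MeLi (THF, 0 °C) to lithium (Z)-2-[4-(benzyloxy)phenyl]ethen-1-olate F10, which is O-alkylated with MOMCl in THF/DMPU to give 4.

Step 12.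
- What may go wrong: slow acylation of the hindered phenol, which leaves time for rearrangement of the activated acid to an N-acylurea and for base-induced loss of benzyl alcohol to a crotonate.
- Fallback: reverse the order of the two acylations, so that the sensitive acid meets the strongly nucleophilic ammonium phenoxide and the robust acid chloride meets the hindered neutral phenol. The benzylated core is centrosymmetric, so the same compound results. It sets out from 16 and 22 and returns at 23.
- Course: 22 is converted with (COCl)2 and catalytic DMF into (3S)-3-(benzyloxy)butanoyl chloride F11. 16 is desilylated with TBAF as in step 8, and the phenoxide 17 is acylated with F11 to 2,5-bis(benzyloxy)-3,6-bis[4-(benzyloxy)phenyl]-4-(methoxymethoxy)phenyl (3S)-3-(benzyloxy)butanoate F12. Acetal cleavage as in step 9 gives 2,5-bis(benzyloxy)-3,6-bis[4-(benzyloxy)phenyl]-4-hydroxyphenyl (3S)-3-(benzyloxy)butanoate F13, and acylation with 3-phenylpropanoyl chloride (Et3N, DMAP) gives 23.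

## Further compounds

F1 | step 6 | 2-{[4-(benzyloxy)phenyl]ethynyl}-4,4,5,5-tetramethyl-1,3,2-dioxaborolane | CC1(C)OB(C#Cc2ccc(OCc3ccccc3)cc2)OC1(C)C
F2 | step 6 | 4-(benzyloxy)-3,6-bis[4-(benzyloxy)phenyl]-5-(methoxymethoxy)-2-(4,4,5,5-tetramethyl-1,3,2-dioxaborolan-2-yl)phenol | Oc1c(B2OC(C)(C)C(C)(C)O2)c(-c2ccc(OCc3ccccc3)cc2)c(OCc2ccccc2)c(OCOC)c1-c1ccc(OCc2ccccc2)cc1
F3 | step 6 | 2-{2,5-bis(benzyloxy)-3,6-bis[4-(benzyloxy)phenyl]-4-(methoxymethoxy)phenyl}-4,4,5,5-tetramethyl-1,3,2-dioxaborolane | CC1(C)OB(c2c(OCc3ccccc3)c(-c3ccc(OCc4ccccc4)cc3)c(OCOC)c(OCc3ccccc3)c2-c2ccc(OCc3ccccc3)cc2)OC1(C)C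
F4 | step 6 | 2,5-bis(benzyloxy)-3,6-bis[4-(benzyloxy)phenyl]-4-(methoxymethoxy)phenol | Oc1c(OCc2ccccc2)c(-c2ccc(OCc3ccccc3)cc2)c(OCOC)c(OCc2ccccc2)c1-c1ccc(OCc2ccccc2)cc1
F5 | step 3 | methyl (2Z)-3-[4-(benzyloxy)phenyl]-2-(methoxymethoxy)prop-2-enoate | COCO/C(C(=O)OC)=C\c1ccc(OCc2ccccc2)cc1
F6 | step 3 | (2Z)-3-[4-(benzyloxy)phenyl]-2-(methoxymethoxy)prop-2-enoic acid | COCO/C(C(=O)O)=C\c1ccc(OCc2ccccc2)cc1
F7 | step 3 | (2Z)-3-[4-(benzyloxy)phenyl]-2-(methoxymethoxy)prop-2-enoyl chloride | COCO/C(C(=O)Cl)=C\c1ccc(OCc2ccccc2)cc1
F8 | step 3 | dipotassium pentacarbonylchromate(2−) | [K+].[K+].O=C=[Cr-2](=C=O)(=C=O)(=C=O)=C=O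
F0 | step 7 | none | none
F9 | step 2 | {[(Z)-2-[4-(benzyloxy)phenyl]ethenyl]oxy}trimethylsilane | C[Si](C)(C)O/C=C\c1ccc(OCc2ccccc2)cc1
F10 | step 2 | lithium (Z)-2-[4-(benzyloxy)phenyl]ethen-1-olate | [Li+].[O-]/C=C\c1ccc(OCc2ccccc2)cc1
F11 | step 12 | (3S)-3-(benzyloxy)butanoyl chloride | C[C@H](OCc1ccccc1)CC(=O)Cl
F12 | step 12 | 2,5-bis(benzyloxy)-3,6-bis[4-(benzyloxy)phenyl]-4-(methoxymethoxy)phenyl (3S)-3-(benzyloxy)butanoate | C[C@H](OCc1ccccc1)CC(=O)Oc1c(OCc2ccccc2)c(-c2ccc(OCc3ccccc3)cc2)c(OCOC)c(OCc2ccccc2)c1-c1ccc(OCc2ccccc2)cc1
F13 | step 12 | 2,5-bis(benzyloxy)-3,6-bis[4-(benzyloxy)phenyl]-4-hydroxyphenyl (3S)-3-(benzyloxy)butanoate | C[C@H](OCc1ccccc1)CC(=O)Oc1c(OCc2ccccc2)c(-c2ccc(OCc3ccccc3)cc2)c(O)c(OCc2ccccc2)c1-c1ccc(OCc2ccccc2)cc1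
A1 | alternative 1 | bis({[4-(benzyloxy)phenyl]ethynyl}oxy)di(propan-2-yl)silane | CC(C)[Si](OC#Cc1ccc(OCc2ccccc2)cc1)(OC#Cc1ccc(OCc2ccccc2)cc1)C(C)C
A2 | alternative 1 | 1,2-di-tert-butoxyethyne | CC(C)(C)OC#COC(C)(C)C
A3 | alternative 1 | 4,7-bis[4-(benzyloxy)phenyl]-5,6-di-tert-butoxy-2,2-di(propan-2-yl)-1,3,2-benzodioxasilole | CC(C)[Si]1(C(C)C)Oc2c(O1)c(-c1ccc(OCc3ccccc3)cc1)c(OC(C)(C)C)c(OC(C)(C)C)c2-c1ccc(OCc2ccccc2)cc1
A4 | alternative 2 | 2,5-bis[4-(benzyloxy)phenyl]-4-[(3-phenylpropanoyl)oxy]phenyl (3S)-3-(benzyloxy)butanoate | C[C@H](OCc1ccccc1)CC(=O)Oc1cc(-c2ccc(OCc3ccccc3)cc2)c(OC(=O)CCc2ccccc2)cc1-c1ccc(OCc2ccccc2)cc1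
A5 | alternative 2 | (3S)-3-(benzyloxy)-1-{2,5-bis(benzyloxy)-3,6-bis[4-(benzyloxy)phenyl]-4-(3-phenylpropanoyl)phenyl}butan-1-one | C[C@H](OCc1ccccc1)CC(=O)c1c(OCc2ccccc2)c(-c2ccc(OCc3ccccc3)cc2)c(C(=O)CCc2ccccc2)c(OCc2ccccc2)c1-c1ccc(OCc2ccccc2)cc1
A6 | alternative 2 | 2,5-bis(benzyloxy)-3,6-bis[4-(benzyloxy)phenyl]-4-[(3-phenylpropanoyl)oxy]phenyl (3S)-3-(benzyloxy)butanoate | C[C@H](OCc1ccccc1)CC(=O)Oc1c(OCc2ccccc2)c(-c2ccc(OCc3ccccc3)cc2)c(OC(=O)CCc2ccccc2)c(OCc2ccccc2)c1-c1ccc(OCc2ccccc2)cc1
A7 | alternative 3 | methyl 3-[4-(benzyloxy)phenyl]-2-oxopropanoate | COC(=O)C(=O)Cc1ccc(OCc2ccccc2)cc1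
A8 | alternative 3 | 2,5-dihydroxy-3,6-bis[4-(benzyloxy)phenyl]cyclohexa-2,5-diene-1,4-dione | O=C1C(O)=C(c2ccc(OCc3ccccc3)cc2)C(=O)C(O)=C1c1ccc(OCc2ccccc2)cc1
A9 | alternative 3 | 3,6-bis[4-(benzyloxy)phenyl]benzene-1,2,4,5-tetrol | Oc1c(O)c(-c2ccc(OCc3ccccc3)cc2)c(O)c(O)c1-c1ccc(OCc2ccccc2)cc1
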